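The earlier runs and the new flask are simulated with made-up constants, noise included.

- Watch the early times: in the red run single product reads 24% after 0.625 d and 18% by 2.50 d, while substrate falls to 25%. So single product is itself being consumed, and I read this as its taking up a second partner to give a double product.

common to all: substrate 0.25 M

| charge | partner | remark | time |
|---|---|---|---|
| teal | 0.017 M | run made earlier |  |
| ochre | 0.081 M | run made earlier |  |
| red | 0.32 M | run made earlier |  |
| north-west | 0.0200 M |  | 8.0 d |
| east | 0.0400 M |  | 8.0 d |
| south | 0.0800 M |  | 8.0 d |
| north-east | 0.150 M |  | 8.0 d |
| north | 0.300 M |  | 8.0 d |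

| run | time / d | single product / % | substrate / % |
|---|---|---|---|
| teal | 1.67 | 5 | 95 |
| teal | 3.00 | 7 | 93 |
| teal | 5.00 | 7 | 96 |
| teal | 6.00 | 5 | 91 |
| teal | 8.00 | 3 | 93 |
| ochre | 0.625 | 16 | 82 |
| ochre | 2.08 | 20 | 77 |
| ochre | 4.00 | 18 | 75 |
| ochre | 6.00 | 18 | 72 |
| ochre | 8.00 | 17 | 73 |
| red | 0.625 | 24 | 42 |
| red | 1.25 | 20 | 28 |
| red | 2.50 | 18 | 25 |
| red | 4.00 | 16 | 24 |
| red | 8.00 | 19 | 27 |

(readings scatter by 1.5 percentage points)

- "hardly changes" means that all values lie within two and a half points (for a concentration: within two and a half percent of the largest)

- amount of single product at the end, in percent of the substrate charged for north-west, east, south, north-east, north, in this order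
- the course of these numbers from the first flask to the last (falls all the way / rises all the way / falls, then rises / hardly changes / rises, then falls)

- My reckoning has two steps: substrate + partner gives single product, then single product + partner gives double product. Let x be the fraction of substrate consumed and M the single product per substrate charged. Partner stands in both rates, so it cancels from their ratio and time drops out of M as a function of x.
- A ratio of 2 between the second and first rate constants, read from the red and ochre levels, gives M = x − x·x, and the partner used per substrate charged is x + x·x.
- Take partner as the limiting reagent and let each flask stop when it is used. Then one number gives the outcome: the equivalents e, partner charged over substrate charged, 1.20 for north. It says how much partner each substrate can claim, and e = x + x·x.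
- Test on the ochre run: e = 0.324 gives M = 19.1% and substrate 74.2%, against last readings of 17% and 73%.
- Test on the red run: e = 1.28 gives 19.4% and 26.3%, against 19% and 27%. These gaps are of the size of the scatter, 1.5 percentage points, but the ratio was read from these same runs, so they show that one number can describe both runs, not that it predicts a new one.
- M tops at x = 0.5, which is e = 0.750, or 0.188 M of partner. I therefore expect a rise, then a fall, with north-east at 24.4% and north at 20.8%.
- The forecast, built on the same ratio (“the second step is about twice as fast as the first”), reads 6.9%, 12.1%, 19%, 24.4% and 20.8% from north-west to north: rises, then falls.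
- The flasks give 6.44%, 11.3%, 17.7%, 22.5% and 18.5% in the same order: rises, then falls.

    substrate + partner → single product (k = 0.300 M⁻¹ h⁻¹)
    substrate + partner → other mono adduct (k = 0.0210 M⁻¹ h⁻¹)
    partner + single product → double product (k = 0.650 M⁻¹ h⁻¹)
    partner + other mono adduct → double product (k = 0.0410 M⁻¹ h⁻¹)
    partner + single product → over-reaction product (k = 0.0130 M⁻¹ h⁻¹)

- In north-west at 0.337 d, single product has a half-life of 4.3 d by its reaction with partner to double product, against 9.3 d for substrate by its reaction to single product, so by these steps single product turns over about twice as fast as substrate, and the row turns at 0.18 M of partner, an e of 0.728. On that ratio, e = 1.20 for north gives substrate left at 29.6% against 29%, and e = 0.600 for north-east gives 57.8% against 57.4%.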